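The decalin is disconnected at C4–C5 and C9–C10 (labdane numbering). C4 is the α-carbon of the C19 ester, so H-atom transfer from a cobalt hydride to an open-chain 2-alkylacrylate generates the tertiary C4 radical. Two 6-endo closures (ring A through C4–C5, ring B through C10–C9) and return of H from C17 give the trans-decalin, its four new stereocentres and the C8(17) methylene in one isomerisation. The precursor is an (S)-5-acetoxy dienynyl acrylate built from geranyl chloride. Its C1 acetate relays absolute configuration. A 2-butynyl terminus stops the cascade and is converted last into the (E)-dienyl side chain by hydrozirconation and vinylation.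

Key step: step 7

Remark: the target is read as the (1S,4R,5S,9R,10S) isomer, a trans-decalin in which the C1 acetate (equatorial), the C19 ester (axial) and the C9 side chain (equatorial) all lie cis to the C20 methyl group.

Step 1
Reactants: 1 geranyl chloride [(2E)-1-chloro-3,7-dimethylocta-2,6-diene]; 2 1-propynylmagnesium bromide
Product: 3 (5E)-6,10-dimethylundeca-5,9-dien-2-yne
Conditions: CuI (5 mol%), THF, 0 °C to rt
Reagents that add atoms: 1-propynylmagnesium bromide (2), CC#C[Mg]Br
Why: Copper-catalysed SN2 cross-coupling of an alkynyl Grignard reagent with a primary allylic chloride should join the propynyl group to the unhindered α-carbon and leave the E-alkene unchanged; no stereocentre is formed.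

Step 2
Reactants: 3
Product: 5 (2E,6E)-2,6-dimethylundeca-2,6-dien-9-ynal, via allylic alcohol 4 (not isolated)
Conditions: SeO2 (0.3 equiv), t-BuOOH, salicylic acid (cat.), CH2Cl2, rt; then MnO2, CH2Cl2, rt
Reagents that add atoms: tert-butyl hydroperoxide, CC(C)(C)OO (oxygen atom, passed on through SeO2, O=[Se]=O)
Why: SeO2 allylic oxidation (ene reaction, then [2,3]-sigmatropic shift) should hydroxylate the E-methyl group of the terminal, least hindered trisubstituted alkene with retention of alkene geometry, and MnO2 oxidation of the crude alcohol/enal mixture converges on the (E)-enal; no stereocentre is formed.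

Step 3
Reactants: 5; 6 methylmagnesium bromide
Product: 8 (3E,7E)-3,7-dimethyldodeca-3,7-dien-10-yn-2-one, via bromomagnesium alkoxide 7 (not isolated)
Conditions: MeMgBr, THF, −78 to 0 °C; then 1,1'-(azodicarbonyl)dipiperidine, rt
Reagents that add atoms: methylmagnesium bromide (6), C[Mg]Br
Why: 1,2-Addition of the Grignard reagent to the enal followed by Mukaiyama oxidation of the magnesium alkoxide (hydride transfer to the azodicarboxamide) should give the methyl enone in one flask, so the transient carbinol stereocentre is of no consequence.

Step 4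
Reactants: 8; 9 methyl 2-(bromomethyl)acrylate
Product: 11 methyl (6E,10E)-6,10-dimethyl-2-methylidene-5-oxopentadeca-6,10-dien-13-ynoate, via lithium enolate 10 (not isolated)
Conditions: LDA, THF, −78 °C; then 9, −78 to −40 °C
Reagents that add atoms: methyl 2-(bromomethyl)acrylate (9), C=C(CBr)C(=O)OC
Why: Kinetic deprotonation at the α'-methyl group and SN2' alkylation (addition–elimination) of the cross-conjugated lithium enolate with the 2-(bromomethyl)acrylate should attach the 2-alkylacrylate unit (C2–C4, C18, C19); no stereocentre is formed.

Step 5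
Reactants: 11
Product: 12 methyl (5S,6E,10E)-5-hydroxy-6,10-dimethyl-2-methylidenepentadeca-6,10-dien-13-ynoate
Conditions: (R)-2-methyl-CBS-oxazaborolidine (20 mol%), catecholborane, toluene, −78 °C
Reagents that add atoms: none
Why: Corey–Bakshi–Shibata reduction, in which the α-methylalkenyl group is the large and the CH2 chain the small ketone substituent, should deliver hydride with the (R)-catalyst to give the (5S)-allylic alcohol (the future C1 stereocentre) without touching the acrylate, alkenes or alkyne at −78 °C.

Step 6
Reactants: 12; 13 acetic anhydride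
Product: 14 methyl (5S,6E,10E)-5-acetoxy-6,10-dimethyl-2-methylidenepentadeca-6,10-dien-13-ynoate
Conditions: Ac2O, Et3N, DMAP (cat.), CH2Cl2, 0 °C
Reagents that add atoms: acetic anhydride (13), CC(=O)OC(C)=O
Why: DMAP-catalysed acylation should install the C1 acetate of the target with retention, which also prevents δ-lactonisation onto the ester.

Step 7
Reactants: 14
Product: 15 methyl (1S,4R,5S,9R,10S)-1-acetoxy-14,15-dinorlabd-8(17)-en-12-yn-19-oate (trans-decalin with equatorial 1-OAc, axial 4-CO2Me, 8-methylene and equatorial 9-but-2-ynyl)
Conditions: Co(dmgBF2)2(H2O)2 (5 mol%; dmgBF2 = (difluoroboryl)dimethylglyoximate), H2 (3 atm), benzene (0.01 M), 50 °C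
Reagents that add atoms: none
Why: Proposed new method: the cobalt hydride formed reversibly from divalent cobalt and H2 should transfer H• only to the CH2 terminus of the 2-alkylacrylate (the one conjugated alkene), giving the tertiary C4 α-ester radical, which closes ring A by 6-endo-trig attack on C5 and then ring B by 6-endo-trig attack of the C10 radical on C9, after which divalent cobalt takes H• from the C17 methyl group of the C8 radical, as in catalytic chain transfer, so that the C8(17) methylene forms and the hydride is regenerated (net isomerisation). The closest known reaction types are the cobaloxime/H2 radical cycloisomerisation of 2-substituted acrylates bearing one alkene acceptor and metal-hydride H-atom-transfer-initiated polyene bicyclisations. Both closures should run through a chair–chair transition state: the E geometry of the C5=C10 alkene sets the trans ring fusion (H5 anti to C20) and that of the C8=C9 alkene places the C9 side chain equatorial. At C4 the planar ester should take the pseudo-axial and the methyl group the pseudo-equatorial position, the sense known from Mn(OAc)3-mediated cyclisations of α-methyl β-keto esters. The C1 acetate, kept pseudo-equatorial so that its C–O bond is not aligned with the alkene π system attacked by the electrophilic radical, should select the alkene face and so fix the absolute configuration. The step needs chemoselective initiation, secured by the inertness of the isolated alkenes, the product methylene and the alkyne to this weak hydride, and complete bicyclisation before H• return, secured by low cobalt concentration and high dilution.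

Step 8
Reactants: 15; 16 vinyl bromide
Product: 19 methyl (1S,4R,5S,9R,10S)-1-acetoxylabda-8(17),12E,14-trien-19-oate (the target), via alkenylzirconocene chloride 17 (not isolated), via alkenylzinc chloride 18 (not isolated)
Conditions: Cp2Zr(H)Cl (2 equiv), THF, rt to 40 °C; then ZnCl2, Pd(PPh3)4 (5 mol%), vinyl bromide, THF, rt
Reagents that add atoms: vinyl bromide (16), C=CBr
Why: Syn-hydrozirconation of the alkyne, equilibrated by excess hydride so that zirconium sits on the less hindered methyl-bearing C13, then Zr-to-Zn transmetalation and Negishi coupling with vinyl bromide with retention should give the (12E)-diene, alkyne hydrozirconation being faster than reduction of the hindered esters or addition to the 1,1-disubstituted alkene.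

Compound list
1 | geranyl chloride, (2E)-1-chloro-3,7-dimethylocta-2,6-diene | CC(C)=CCC/C(C)=C/CCl | starting material
2 | 1-propynylmagnesium bromide | CC#C[Mg]Br | starting material
3 | (5E)-6,10-dimethylundeca-5,9-dien-2-yne | CC(C)=CCC/C(C)=C/CC#CC | intermediate
4 | (2E,6E)-2,6-dimethylundeca-2,6-dien-9-yn-1-ol | OC/C(C)=C/CC/C(C)=C/CC#CC | intermediate
5 | (2E,6E)-2,6-dimethylundeca-2,6-dien-9-ynal | O=C/C(C)=C/CC/C(C)=C/CC#CC | intermediate
6 | methylmagnesium bromide | C[Mg]Br | starting material
7 | bromomagnesium (3E,7E)-3,7-dimethyldodeca-3,7-dien-10-yn-2-olate (racemic) | CC(O[Mg]Br)/C(C)=C/CC/C(C)=C/CC#CC | intermediate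
8 | (3E,7E)-3,7-dimethyldodeca-3,7-dien-10-yn-2-one | CC(=O)/C(C)=C/CC/C(C)=C/CC#CC | intermediate
9 | methyl 2-(bromomethyl)acrylate | C=C(CBr)C(=O)OC | starting material
10 | lithium (3E,7E)-3,7-dimethyldodeca-1,3,7-trien-10-yn-2-olate | [Li]OC(=C)/C(C)=C/CC/C(C)=C/CC#CC | intermediate
11 | methyl (6E,10E)-6,10-dimethyl-2-methylidene-5-oxopentadeca-6,10-dien-13-ynoate | C=C(CCC(=O)/C(C)=C/CC/C(C)=C/CC#CC)C(=O)OC | intermediate
12 | methyl (5S,6E,10E)-5-hydroxy-6,10-dimethyl-2-methylidenepentadeca-6,10-dien-13-ynoate | C=C(CC[C@H](O)/C(C)=C/CC/C(C)=C/CC#CC)C(=O)OC | intermediate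
13 | acetic anhydride | CC(=O)OC(C)=O | starting material
14 | methyl (5S,6E,10E)-5-acetoxy-6,10-dimethyl-2-methylidenepentadeca-6,10-dien-13-ynoate | C=C(CC[C@H](OC(C)=O)/C(C)=C/CC/C(C)=C/CC#CC)C(=O)OC | intermediate
15 | methyl (1S,4R,5S,9R,10S)-1-acetoxy-14,15-dinorlabd-8(17)-en-12-yn-19-oate | CC#CC[C@@H]1C(=C)CC[C@H]2[C@@]1(C)[C@@H](OC(C)=O)CC[C@@]2(C)C(=O)OC | intermediate
16 | vinyl bromide | C=CBr | starting material
17 | (E)-alkenylzirconocene chloride from 15 (Zr on C13, H on C12, cyclopentadienyl rings drawn σ-bonded) | C\C([Zr](Cl)(C3C=CC=C3)C4C=CC=C4)=C/C[C@@H]1C(=C)CC[C@H]2[C@@]1(C)[C@@H](OC(C)=O)CC[C@@]2(C)C(=O)OC | intermediate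
18 | (E)-alkenylzinc chloride from 17 (Zn on C13) | C\C([Zn]Cl)=C/C[C@@H]1C(=C)CC[C@H]2[C@@]1(C)[C@@H](OC(C)=O)CC[C@@]2(C)C(=O)OC | intermediate
19 | methyl (1S,4R,5S,9R,10S)-1-acetoxylabda-8(17),12E,14-trien-19-oate (CNP0235031.1) | C=C/C(C)=C/C[C@@H]1C(=C)CC[C@H]2[C@@]1(C)[C@@H](OC(C)=O)CC[C@@]2(C)C(=O)OC | target

Total step count: 8. Longest linear sequence: 8 steps (from geranyl chloride 1).

Steps most likely to fail

1. Step 7 (proposed new method). What may go wrong: return of the hydrogen atom to cobalt after the first ring closure (monocyclic products), simple hydrogenation of the acrylate, poor facial selectivity with respect to the C1 acetate, or closure at C4 with the ester equatorial. The fallback uses a known reaction type for the same C4–C5/C10–C9 bond pair, the Mn(OAc)3/Cu(OAc)2 oxidative radical bicyclisation of an α-methyl β-keto ester; it sets out from 5 and returns at 15. Enal 5 would undergo a Ti(OiPr)4/(S)-BINOL-catalysed vinylogous Mukaiyama aldol addition with 1-methoxy-2-methyl-1,3-bis(trimethylsilyloxy)buta-1,3-diene to give the (5S)-δ-hydroxy β-keto ester F1 (the BINOL antipode is chosen by analogy with aryl aldehydes). TBSCl/imidazole would give the silyl ether F2. Mn(OAc)3·2H2O (2 equiv) with Cu(OAc)2·H2O in AcOH would close both rings and end by copper-mediated loss of a C17 hydrogen, giving the 3-oxo bicycle F3 with the ester axial. The C3 ketone would be removed through the tosylhydrazone F4 (TsNHNH2, EtOH, heat) and its reduction with catecholborane/NaOAc to the silyl ether F5. TBAF would give the C1 alcohol F6, and acetylation (Ac2O, Et3N, DMAP) would give 15.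

2. Step 8. What may go wrong: erosion of regiocontrol in the hydrozirconation and reduction of the acetate or methyl ester by the zirconium hydride during equilibration. The fallback sets out from 15 and returns at 19 with no new compound. It is a palladium-catalysed reductive hydrovinylation (Pd(OAc)2, PPh3, vinyl bromide 16, HCO2H, Et3N, DMF, 50 °C). The vinylpalladium bromide would add syn across the alkyne with the vinyl group on the less hindered methyl-bearing C13, and formate would reduce the alkenylpalladium at C12. No hydride reagent meets the esters.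

3. Step 2. What may go wrong: oxidation at the allylic positions of the internal alkene or at the doubly activated allylic/propargylic CH2 instead of the terminal E-methyl group, and over-oxidation. The fallback sets out from 3 and returns at 8, bypassing steps 2 and 3 by cleaving the terminal alkene instead of oxidising its methyl group. NBS in aqueous THF at 0 °C would give the terminal bromohydrin F7. K2CO3 in MeOH would close it to the terminal epoxide F8. HIO4 in aqueous THF would cleave the epoxide to (4E)-4-methylnon-4-en-7-ynal F9. A Wittig reaction with 3-(triphenylphosphoranylidene)butan-2-one (toluene, 80 °C) would give the (E)-enone 8.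

Further compounds
F1 | step 7 | methyl (5S,6E,10E)-5-hydroxy-2,6,10-trimethyl-3-oxopentadeca-6,10-dien-13-ynoate (C2 epimers) | COC(=O)C(C)C(=O)C[C@H](O)/C(C)=C/CC/C(C)=C/CC#CC
F2 | step 7 | tert-butyldimethylsilyl ether of F1 | COC(=O)C(C)C(=O)C[C@H](O[Si](C)(C)C(C)(C)C)/C(C)=C/CC/C(C)=C/CC#CC
F3 | step 7 | 3-oxo analogue of 15 with a 1-(tert-butyldimethylsilyloxy) group in place of the acetate | CC#CC[C@@H]1C(=C)CC[C@H]2[C@@]1(C)[C@@H](O[Si](C)(C)C(C)(C)C)CC(=O)[C@@]2(C)C(=O)OC
F4 | step 7 | tosylhydrazone of F3 | CC#CC[C@@H]1C(=C)CC[C@H]2[C@@]1(C)[C@@H](O[Si](C)(C)C(C)(C)C)CC(=NNS(=O)(=O)c3ccc(C)cc3)[C@@]2(C)C(=O)OC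
F5 | step 7 | 1-(tert-butyldimethylsilyloxy) analogue of 15 | CC#CC[C@@H]1C(=C)CC[C@H]2[C@@]1(C)[C@@H](O[Si](C)(C)C(C)(C)C)CC[C@@]2(C)C(=O)OC
F6 | step 7 | 1-hydroxy analogue of 15 | CC#CC[C@@H]1C(=C)CC[C@H]2[C@@]1(C)[C@@H](O)CC[C@@]2(C)C(=O)OC
F0 | step 8 | none | none
F7 | step 2 | (6E)-3-bromo-2,6-dimethylundec-6-en-9-yn-2-ol (racemic) | CC(C)(O)C(Br)CC/C(C)=C/CC#CC
F8 | step 2 | 2,2-dimethyl-3-[(3E)-3-methyloct-3-en-6-yn-1-yl]oxirane (racemic) | CC1(C)OC1CC/C(C)=C/CC#CC
F9 | step 2 | (4E)-4-methylnon-4-en-7-ynal | O=CCC/C(C)=C/CC#CC
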